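An easy step comes first: multiplying each percentage of D by the charge of E turns the readings into concentrations. In a closed, stirred flask, E may turn reversibly into L or D, and L may exchange with crystals Z.

| setting | alpha | gamma | flask |
|---|---|---|---|
| E | 0.40 M | 1.6 M | 0.80 M |
| remark | run made earlier | run made earlier |  |
| time |  |  | 15 min |

| run | time / min | D / % | L / % |
|---|---|---|---|
| alpha | 1.00 | 19 | 71 |
| alpha | 2.00 | 18 | 71 |
| alpha | 5.00 | 25 | 68 |
| alpha | 12.0 | 23 | 65 |
| gamma | 1.00 | 12 | 82 |
| gamma | 2.00 | 11 | 86 |
| gamma | 5.00 | 9 | 88 |
| gamma | 12.0 | 6 | 90 |

(each reading ± 1.5 percentage points)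

- amounts and yields of L count Z too
- given per volume of solution although it is solid: Z
- steps that have been proposed: E <-> L; E <-> D; Z <-> L

- share of D in D plus L at 0.60 s
- share of D in D plus L at 15 min
- which of D and L there is more of at 15 min

The ladder starts at 1.00 min, where D plus L already reads 90.0% in alpha and 94.0% in gamma. The share of D then is 21.1% in alpha and 12.8% in gamma, so the shares have already moved apart with the charge. The reckoning made here therefore puts the share at 0.60 s below gamma's reading at 1.00 min, without a firmer number. The share that early is the kinetic end of kinetic against thermodynamic control.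

On the next rung, D moves over minutes: at 1.00 min, alpha reads 0.0760 M of D and gamma 0.192 M. On the last rung, at 12.0 min, alpha reads 0.0920 M, nearly the same as gamma's 0.0960 M, although the charges differ by a factor of 4.00. Gamma's reading serves as the held level of D, the concentration at which D stands late, as expected if crystals hold dissolved L and the proposed steps tie E and D to it.

Gamma's E at 12.0 min, taken by difference from two scattered readings, is 0.0640 M. The flask's charge lies between those of alpha and gamma, and 15 min is later than the last readings. The reckoning made here for the flask, with crystals assumed and gamma's two levels carried over, gives D 12.0% of the charge, a share of 13.0%, and L ahead.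

The forecast gives 11% early, 13% late and L ahead, on the reading “D is heading for about 0.09 M”.

The flask gives 6.72% at 0.60 s and 13.2% at 15 min, with L at 82.3% and D at 12.5%.

    E ⇌ L (K = 0.460, k = 0.170 s⁻¹)
    E ⇌ D (K = 2.40, k = 0.0110 s⁻¹)
    Z ⇌ L, rate k3*(cs3 - [L]) while solid is left; crystals form when [L] > cs3 (solubility = 19.0 mM, k = 0.190 s⁻¹)

The flask's D at 15.0 min equals 0.100 M, close to the held level. The same reckoning on the neighbour charged with 0.20 M of E puts D at 48.0% of that charge. At 15.0 min, that neighbour holds Z, which is counted in L, at 21.6% and E at 20.6%. There D, not L, holds the largest part of the charge, with L at 31.1% and D at 48.4%.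

Readings and results come from a simulation from invented constants; the scatter is artificial.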